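The azepine ring N4–C5–C6–C7–C8–C9–C9a (tuberostemonine numbering) is disconnected at C6–C7. Its four methylenes C5–C8 carry no functionality and lie between pyrrole N4 and the stereocentre C9, so an N4-allyl/C9-allyl pair is a traceless precursor: ring-closing metathesis with in-situ hydrogenation closes this seven-membered ring as the last ring, under neutral conditions that spare the ionisable pyrrolylic C18–O bond and the epimerisable C13 and C20 methyl centres. The precursor is the complete pyrrole bis-lactone diene, whose N-allyl group earlier served as the activating N-substituent in the organocatalytic Friedel–Crafts step that set C9; carbocycle and fused lactone arise from a butenolide Friedel–Crafts–Michael closure.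

Key step: step 10

Remark: atoms are named by tuberostemonine numbering (pyrrole C9a, C1, C2, C3; carbocycle C9–C10(Et)–C11(O)–C12; fused lactone C13(Me)–C14; pendant lactone C18(O)–C19–C20(Me)–C21), and half-ester 12 is taken to be a catalogue compound (otherwise one step from dimethyl (S)-methylsuccinate by saponification of the unhindered ester).

Step 1
Reactants: 1 (E)-pent-2-ene; 2 but-2-ynal
Product: 4 (3R,4R)-3-ethylhept-1-en-5-yn-4-ol, via pentenyl-Ipc2-borane 3 (not isolated)
Conditions: 1, n-BuLi, KOt-Bu, THF, −78 → −45 °C; (+)-Ipc2BOMe, −78 °C; BF3·OEt2, then 2, −78 °C; NaOH, H2O2, 0 °C → rt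
Reagents that add atoms: none
Why: Brown-type γ-alkylallylboration through a closed chair transition state, in which the E-pentenyl geometry should give the anti C10/C11 relationship and the Ipc groups derived from (−)-α-pinene select the aldehyde face that gives 11R (and with it 10R).

Step 2
Reactants: 4 (3R,4R)-3-ethylhept-1-en-5-yn-4-ol
Product: 5 (3R,4R,5Z)-3-ethyl-6-iodohepta-1,5-dien-4-ol
Conditions: Red-Al, THF, 0 °C → rt; then I2, −78 °C
Reagents that add atoms: iodine (II)
Why: Hydroxyl-directed trans-hydroalumination of the propargylic alcohol (Corey-type Red-Al reduction) gives a cyclic alkenylalanate that is iodinated with retention, so iodine ends on the distal carbon cis to the carbinol and no stereocentre is touched.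

Step 3
Reactants: 5 (3R,4R,5Z)-3-ethyl-6-iodohepta-1,5-dien-4-ol
Product: 6 (5R)-3-methyl-5-[(3R)-pent-1-en-3-yl]furan-2(5H)-one
Conditions: PdCl2(PPh3)2 (5 mol %), CO (3 bar), K2CO3, THF, 40 °C
Reagents that add atoms: carbon monoxide ([C-]#[O+])
Why: Oxidative addition of Pd(0) into the vinyl iodide, CO insertion and intramolecular capture by the cis hydroxyl (carbonylative lactonisation, Stille-type butenolide synthesis) should close the 3-methylbutenolide with C11 unchanged.

Step 4
Reactants: 6 (5R)-3-methyl-5-[(3R)-pent-1-en-3-yl]furan-2(5H)-one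
Product: 7 (2E,4R)-4-[(2R)-4-methyl-5-oxo-2,5-dihydrofuran-2-yl]hex-2-enal
Conditions: crotonaldehyde (5 equiv), Hoveyda–Grubbs II (5 mol %), CH2Cl2, 40 °C
Reagents that add atoms: (E)-crotonaldehyde (C/C=C/C=O)
Why: Olefin cross-metathesis of the monosubstituted olefin with excess crotonaldehyde is E-selective, and the trisubstituted, electron-poor butenolide olefin does not enter the catalytic cycle.

Step 5
Reactants: 7 (2E,4R)-4-[(2R)-4-methyl-5-oxo-2,5-dihydrofuran-2-yl]hex-2-enal; 8 1-allylpyrrole
Product: 9 (3R,4R)-4-[(2R)-4-methyl-5-oxo-2,5-dihydrofuran-2-yl]-3-[1-(prop-2-en-1-yl)-1H-pyrrol-2-yl]hexanal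
Conditions: 8 (5 equiv), (5R)-5-benzyl-2,2,3-trimethylimidazolidin-4-one·TFA (20 mol %), THF/H2O 95:5, −30 °C
Reagents that add atoms: none
Why: Iminium-catalysed Friedel–Crafts alkylation (MacMillan type), in which the benzyl group of the (5R)-imidazolidinone shields one face of the E-iminium so that pyrrole C2 adds to the other and sets 9R under catalyst control, while excess pyrrole suppresses 2,5-dialkylation.

Step 6
Reactants: 9 (3R,4R)-4-[(2R)-4-methyl-5-oxo-2,5-dihydrofuran-2-yl]-3-[1-(prop-2-en-1-yl)-1H-pyrrol-2-yl]hexanal
Product: 10 (5R)-3-methyl-5-{(3R,4R)-4-[1-(prop-2-en-1-yl)-1H-pyrrol-2-yl]hept-6-en-3-yl}furan-2(5H)-one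
Conditions: CH2I2, Zn, Ti(OiPr)4, THF, rt
Reagents that add atoms: diiodomethane (ICI)
Why: Takai–Lombardo methylenation turns the aldehyde into the C9-allyl group under non-basic conditions, so the acidic butenolide γ-hydrogen at C11 should not be epimerised.

Step 7
Reactants: 10 (5R)-3-methyl-5-{(3R,4R)-4-[1-(prop-2-en-1-yl)-1H-pyrrol-2-yl]hept-6-en-3-yl}furan-2(5H)-one
Product: 11 (9R,10R,11R,12S,13S)-tricyclic pyrrole lactone: 1,7-diallyl-6-ethyl-4,5,6,7-tetrahydroindole cis-fused across C4–C5 to an α-methyl-γ-butyrolactone (lactone O on indole C5, CHMe on indole C4)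
Conditions: Me2AlCl (2 equiv), CH2Cl2 (5 mM), −78 → 0 °C; aq NaHCO3 at −78 °C
Reagents that add atoms: none
Why: Lewis-acid-promoted intramolecular Friedel–Crafts conjugate addition (6-exo-trig) of pyrrole C1 to the butenolide β-carbon C12, in which the C10–C11 tether reaches only one face and so makes the lactone cis-fused (12S), and the aluminium enolate left after the pyrrolium proton is lost as methane should be protonated from the convex face to place the C13 methyl endo (13S).

Step 8
Reactants: 11 tricyclic pyrrole lactone; 12 (3S)-4-methoxy-3-methyl-4-oxobutanoic acid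
Product: 14 methyl (2S)-2-methyl-4-oxo-4-(pyrrol-3-yl of 11)butanoate (C3-acylated 11), via mixed anhydride 13 (not isolated)
Conditions: 12, (CF3CO)2O, CH2Cl2, 0 °C; then 11, 2,6-lutidine, 0 °C → rt
Reagents that add atoms: none
Why: Friedel–Crafts acylation of the electron-rich pyrrole by the mixed trifluoroacetic anhydride should occur at C3, the only free α-position, and the C20 centre lies β to the acylating carbonyl and cannot racemise.

Step 9
Reactants: 14 C3-acylated tricyclic keto ester
Product: 16 (9R,10R,11R,12S,13S,18R,20S)-bis-lactone diene (11 carrying at pyrrole C3 the trans-4-methyl-5-oxotetrahydrofuran-2-yl ring), via hydroxy ester 15 (not isolated)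
Conditions: (S)-Me-CBS (30 mol %), catecholborane, toluene, −40 °C; MeOH; then toluene, 2-hydroxypyridine (cat.), 40 °C
Reagents that add atoms: none
Why: CBS reduction, in which the (S)-oxazaborolidine binds the ketone anti to the pyrrolyl group (large substituent) and should deliver hydride to give the 18R carbinol, which lactonises onto the methyl ester with loss of methanol to the trans-α-methyl-γ-butyrolactone without acid.

Step 10
Reactants: 16 bis-lactone diene
Product: 18 target (CNP0232452.1, 9R,10R,11R,12S,13S,18R,20S), via dehydroazepine 17 (not isolated)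
Conditions: Grubbs II (5 mol %), CH2Cl2 (3 mM), 40 °C; then H2 (7 bar), 50 °C, same pot
Reagents that add atoms: none
Why: Ring-closing olefin metathesis: the Ru alkylidene loads on one allyl group, undergoes intramolecular [2+2]/retro-[2+2] with the other and expels ethene to give the C6=C7 cycloheptene 17; the closest known reactions are RCM of N-allyl-2-(but-3-enyl)pyrroles to dihydropyrrolo[1,2-a]azepines and tandem RCM–hydrogenation in which H2 converts the spent carbene into a Ru hydride. The azepine is closed by forming the C6–C7 bond of a 1,8-diene whose two arms are held close by the planar N4–C9a bond of the pyrrole. No stereocentre is created, and the C9 centre set in step 5 is simply carried into the ring. The step needs cyclisation over oligomerisation (secured by dilution and the pre-organised diene), chemoselectivity (the two terminal olefins are the only reactive alkenes, since the butenolide was consumed in step 7) and neutrality (no acid or base, so the ionisable C18–O bond and the C13 and C20 methyl centres are untouched). Hydrogenation should then remove only the new disubstituted olefin, because the pyrrole and both lactones are inert to the Ru hydride.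

Compound list
1 | (E)-pent-2-ene | C/C=C/CC | starting material
2 | but-2-ynal | CC#CC=O | starting material
3 | (E)-pent-2-en-1-yl-di(isopinocampheyl)borane, Ipc groups from (−)-α-pinene | CC/C=C/CB([C@H]1C[C@H]2C[C@@H]([C@@H]1C)C2(C)C)[C@H]1C[C@H]2C[C@@H]([C@@H]1C)C2(C)C | intermediate
4 | (3R,4R)-3-ethylhept-1-en-5-yn-4-ol | CC[C@H](C=C)[C@@H](O)C#CC | intermediate
5 | (3R,4R,5Z)-3-ethyl-6-iodohepta-1,5-dien-4-ol | CC[C@H](C=C)[C@@H](O)/C=C(/C)I | intermediate
6 | (5R)-3-methyl-5-[(3R)-pent-1-en-3-yl]furan-2(5H)-one | CC[C@H](C=C)[C@H]1OC(=O)C(C)=C1 | intermediate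
7 | (2E,4R)-4-[(2R)-4-methyl-5-oxo-2,5-dihydrofuran-2-yl]hex-2-enal | CC[C@H](/C=C/C=O)[C@H]1OC(=O)C(C)=C1 | intermediate
8 | 1-allylpyrrole [1-(prop-2-en-1-yl)-1H-pyrrole] | C=CCn1cccc1 | starting material
9 | (3R,4R)-4-[(2R)-4-methyl-5-oxo-2,5-dihydrofuran-2-yl]-3-[1-(prop-2-en-1-yl)-1H-pyrrol-2-yl]hexanal | CC[C@H]([C@@H](CC=O)c1cccn1CC=C)[C@H]1OC(=O)C(C)=C1 | intermediate
10 | (5R)-3-methyl-5-{(3R,4R)-4-[1-(prop-2-en-1-yl)-1H-pyrrol-2-yl]hept-6-en-3-yl}furan-2(5H)-one | CC[C@H]([C@@H](CC=C)c1cccn1CC=C)[C@H]1OC(=O)C(C)=C1 | intermediate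
11 | (9R,10R,11R,12S,13S)-tricyclic pyrrole lactone: 1,7-diallyl-6-ethyl-4,5,6,7-tetrahydroindole cis-fused at C4–C5 to an α-methyl-γ-butyrolactone | CC[C@H]1[C@H]2OC(=O)[C@@H](C)[C@H]2c2ccn(CC=C)c2[C@@H]1CC=C | intermediate
12 | (3S)-4-methoxy-3-methyl-4-oxobutanoic acid [(S)-2-methylsuccinic acid 1-methyl ester] | OC(=O)C[C@H](C)C(=O)OC | starting material
13 | (3S)-4-methoxy-3-methyl-4-oxobutanoic trifluoroacetic anhydride | FC(F)(F)C(=O)OC(=O)C[C@H](C)C(=O)OC | intermediate
14 | tricyclic lactone 11 acylated at pyrrole C3 with the (S)-3-(methoxycarbonyl)butanoyl group (keto ester; 9R,10R,11R,12S,13S,20S) | CC[C@H]1[C@H]2OC(=O)[C@@H](C)[C@H]2c2cc(C(=O)C[C@H](C)C(=O)OC)n(CC=C)c2[C@@H]1CC=C | intermediate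
15 | corresponding (18R)-hydroxy ester | CC[C@H]1[C@H]2OC(=O)[C@@H](C)[C@H]2c2cc([C@H](O)C[C@H](C)C(=O)OC)n(CC=C)c2[C@@H]1CC=C | intermediate
16 | N4,C9-diallyl bis-lactone (9R,10R,11R,12S,13S,18R,20S), pendant lactone trans | CC[C@H]1[C@H]2OC(=O)[C@@H](C)[C@H]2c2cc([C@H]3C[C@H](C)C(=O)O3)n(CC=C)c2[C@@H]1CC=C | intermediate
17 | 6,7-didehydro target (Z-olefin C6=C7 in the azepine) | CC[C@H]1[C@H]2OC(=O)[C@@H](C)[C@H]2c2cc([C@H]3C[C@H](C)C(=O)O3)n3c2[C@@H]1C/C=C\C3 | intermediate
18 | target CNP0232452.1 (9R,10R,11R,12S,13S,18R,20S) | CC[C@H]1[C@H]2OC(=O)[C@@H](C)[C@H]2c2cc([C@H]3C[C@H](C)C(=O)O3)n3c2[C@@H]1CCCC3 | target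

Total step count: 10. Longest linear sequence: 10 steps (1/2 → 18).

Steps most likely to fail

Step 7. Conjugate addition to the α-methylbutenolide may be slow, so that intermolecular alkylation through the free pyrrole α-position C3 and Lewis-acid-induced olefin reactions take over; protonation of the enolate may also be unselective at C13. The fallback closes the ring by a radical instead of an ionic process and sets out from 10. Acylation with 13 under the conditions of step 8 should give the C3-acylpyrrole butenolide F1. The acyl group blocks C3 and directs iodination (NIS, THF, −20 °C) to C1, giving the iodide F2. Bu3SnH/AIBN (benzene, 80 °C, slow addition) then generates the C1 pyrrolyl radical, which should add 6-exo to the butenolide rather than 5-exo to the C9-allyl group (that would give a strained 5,5-fused ring). The lactone α-radical takes hydrogen from the convex face, and the route is rejoined at 14.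

Step 9. Hydride delivery to the vinylogous-amide ketone may be sluggish, so that uncatalysed reduction erodes facial selectivity at C18, and the pyrrolylic borate may ionise and scramble or deoxygenate C18. The fallback makes C18 by C–C bond formation instead of reduction and sets out from 11. Vilsmeier–Haack formylation (POCl3, DMF, 0 °C) should give the C3-carbaldehyde F3. The dialkylzinc made from methyl (R)-3-iodo-2-methylpropanoate (Et2Zn, CuI cat.) is then added under Ti(OiPr)4/(1S,2S)-1,2-bis(trifluoromethanesulfonamido)cyclohexane catalysis (toluene, −20 °C), which should give the zinc alkoxide of 15 with catalyst control at C18. This lactonises on work-up, and the route is rejoined at 16 (through 15).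

Step 1. Metalation of pentene may be incompletely regioselective and the pentenylpotassium may equilibrate from E to Z, which erodes the anti ratio; the small alkynyl aldehyde may also give lower facial selectivity. The fallback is a catalytic asymmetric Nozaki–Hiyama pentenylation that sets out from 2 and gives 4 directly (no new compound, F0): (E)-1-bromopent-2-ene, CrCl3 with a chiral carbazole-bis(oxazoline) ligand, Mn, TMSCl, Et3N, THF, rt. The pentenylchromium(III) reagent reacts through a chair to the anti adduct whatever the bromide geometry, and the ligand fixes 11R.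

Further compounds
F1 | step 7 | methyl (2S)-4-{1-allyl-5-[(4R,5R)-5-((2R)-4-methyl-5-oxo-2,5-dihydrofuran-2-yl)hept-1-en-4-yl]-1H-pyrrol-2-yl}-2-methyl-4-oxobutanoate | CC[C@H]([C@@H](CC=C)c1ccc(C(=O)C[C@H](C)C(=O)OC)n1CC=C)[C@H]1OC(=O)C(C)=C1
F2 | step 7 | 4-iodopyrrole derived from F1 (iodine on the ring carbon next to the alkyl-bearing carbon, i.e. C1) | CC[C@H]([C@@H](CC=C)c1c(I)cc(C(=O)C[C@H](C)C(=O)OC)n1CC=C)[C@H]1OC(=O)C(C)=C1
F3 | step 9 | pyrrole C3-carbaldehyde of tricyclic lactone 11 | CC[C@H]1[C@H]2OC(=O)[C@@H](C)[C@H]2c2cc(C=O)n(CC=C)c2[C@@H]1CC=C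
F0 | step 1 | none | none
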